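**Retrosynthetic overview**

1. Target locants (3,7-dioxabicyclo[3.3.0]octane): C1 (C–OH bridgehead), C2 (syringyl carbon), O3, C4 (CH2), C5 (CH bridgehead), C6 (guaiacyl carbon), O7, C8 (CH2); ring A = C1–C8–O7–C6–C5, ring B = C1–C2–O3–C4–C5.
2. Last disconnection: O7–C6 of ring A, closed by 5-exo trapping of the guaiacyl p-quinone methide by the C8 hydroxyl; before that the guaiacyl ring is attached at C6 by aryl Grignard addition to a lactol (C6 starts as a lactone carbonyl).
3. Key disconnection: C4–C5 and O3–C2 together, i.e. formaldehyde (C4, O3) is taken out of ring B, leaving a C2–C5 bond: a cyclopropane C1–C2–C5 fused to the ring-A lactone.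
4. Enabling feature: the free 4-OH of the syringyl ring is para to benzylic C2, and C2 and C5 are 1,3-related across carbinol carbon C1. As its phenoxide the ring can expel C5 from C2 (p-quinone methide at C2, enolate at C5 stabilised by the C6 lactone carbonyl and a temporary benzyl ester), so the cyclopropane C2–C5 bond is a latent 1,3-dipole for CH2=O.
5. The cyclopropane comes from an enantioselective intramolecular cyclopropanation of an allyl diazomalonate (C5 carbene onto the C1=C2 enol ether, tether O7–C8) built from syringaldehyde, methyl benzyloxyacetate and monobenzyl malonate. Ring order: lactone ring A plus cyclopropane, then ring B, then ring A is opened to the lactol, arylated and closed again.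

Key step: step 7

Remark: the sense of induction of Rh2(NTTL)4 with 10 cannot be taken from a direct precedent; the catalyst enantiomer used is the one that favours the configuration drawn. Target locants are used in the Why lines.

**Route**

Step 1
Reactants: 1 syringaldehyde (4-hydroxy-3,5-dimethoxybenzaldehyde)
Product: 2 4-[(tert-butyldimethylsilyl)oxy]-3,5-dimethoxybenzaldehyde
Conditions: TBSCl, imidazole, DMF, rt
Reagents that add atoms: tert-butyldimethylsilyl chloride (TBSCl), CC(C)(C)[Si](C)(C)Cl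
Why: Imidazole-promoted silylation of a phenol; the aryl silyl ether is the latent phenoxide that triggers step 7, and no stereocenter is formed.

Step 2
Reactants: 2 4-[(tert-butyldimethylsilyl)oxy]-3,5-dimethoxybenzaldehyde; 3 methyl 2-(benzyloxy)acetate
Product: 6 methyl (Z)-2-(benzyloxy)-3-{4-[(tert-butyldimethylsilyl)oxy]-3,5-dimethoxyphenyl}prop-2-enoate, via lithium aldolate 4 (not isolated), via mesylate 5 (not isolated)
Conditions: LiN(i-Pr)2, 3, THF, −78 °C; then 2; then MsCl, −78 → 0 °C; then DBU, 0 °C → rt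
Reagents that add atoms: none
Why: Glycolate ester aldol addition followed by mesylation and E1cB elimination (aldol condensation) should give the α-alkoxy acrylate, the (Z)-isomer (aryl trans to the ester) being the thermodynamically favoured geometry.

Step 3
Reactants: 6 methyl (Z)-2-(benzyloxy)-3-{4-[(tert-butyldimethylsilyl)oxy]-3,5-dimethoxyphenyl}prop-2-enoate
Product: 7 (Z)-2-(benzyloxy)-3-{4-[(tert-butyldimethylsilyl)oxy]-3,5-dimethoxyphenyl}prop-2-en-1-ol
Conditions: i-Bu2AlH (2.3 equiv), CH2Cl2, −78 °C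
Reagents that add atoms: none
Why: 1,2-Reduction of an α,β-unsaturated ester with i-Bu2AlH at low temperature gives the allylic alcohol (future C8–O7) and leaves the enol ether and the aryl silyl ether untouched.

Step 4
Reactants: 7 (Z)-2-(benzyloxy)-3-{4-[(tert-butyldimethylsilyl)oxy]-3,5-dimethoxyphenyl}prop-2-en-1-ol; 8 3-(benzyloxy)-3-oxopropanoic acid (monobenzyl malonate)
Product: 9 benzyl (Z)-2-(benzyloxy)-3-{4-[(tert-butyldimethylsilyl)oxy]-3,5-dimethoxyphenyl}prop-2-en-1-yl propanedioate
Conditions: DCC, DMAP (cat.), CH2Cl2, 0 °C → rt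
Reagents that add atoms: none
Why: Steglich esterification joins the acid-sensitive enol ether alcohol to the malonic half-ester under neutral conditions, bringing in C5 and C6.

Step 5
Reactants: 9 benzyl (Z)-2-(benzyloxy)-3-{4-[(tert-butyldimethylsilyl)oxy]-3,5-dimethoxyphenyl}prop-2-en-1-yl propanedioate
Product: 10 1-benzyl 3-[(Z)-2-(benzyloxy)-3-{4-[(tert-butyldimethylsilyl)oxy]-3,5-dimethoxyphenyl}prop-2-en-1-yl] 2-diazopropanedioate
Conditions: p-ABSA, Et3N, MeCN, 0 °C → rt
Reagents that add atoms: 4-acetamidobenzenesulfonyl azide (p-ABSA), CC(=O)Nc1ccc(cc1)S(=O)(=O)N=[N+]=[N-]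
Why: Regitz diazo transfer onto the activated methylene of a malonate diester is routine and touches no other group.

Step 6
Reactants: 10 1-benzyl 3-[(Z)-2-(benzyloxy)-3-{4-[(tert-butyldimethylsilyl)oxy]-3,5-dimethoxyphenyl}prop-2-en-1-yl] 2-diazopropanedioate
Product: 11 benzyl (1S,5S,6S)-5-(benzyloxy)-6-{4-[(tert-butyldimethylsilyl)oxy]-3,5-dimethoxyphenyl}-2-oxo-3-oxabicyclo[3.1.0]hexane-1-carboxylate
Conditions: Rh2(NTTL)4 (1–2 mol %, enantiomer giving 11), CH2Cl2, slow addition of 10, 40 °C
Reagents that add atoms: none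
Why: Rhodium-carbene intramolecular cyclopropanation of an allyl diazomalonate onto the electron-rich enol ether alkene; the five-membered tether forces cis fusion, the (Z)-geometry is transferred stereospecifically (aryl cis to the benzyloxy group), and the chiral dirhodium carboxylate selects the alkene face and so the absolute configuration of the benzyloxy carbon (target C1), the only centre of 11 that is carried unchanged to the target.

Step 7
Reactants: 11 benzyl (1S,5S,6S)-5-(benzyloxy)-6-{4-[(tert-butyldimethylsilyl)oxy]-3,5-dimethoxyphenyl}-2-oxo-3-oxabicyclo[3.1.0]hexane-1-carboxylate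
Product: 15 benzyl (1S,5S,6R)-5-(benzyloxy)-6-(4-hydroxy-3,5-dimethoxyphenyl)-2-oxo-3,7-dioxabicyclo[3.3.0]octane-1-carboxylate, via tetrabutylammonium phenoxide 12 (not isolated), via quinone methide enolate 13 (not isolated), via hydroxymethyl alkoxide 14 (not isolated)
Conditions: Bu4NF (1.1 equiv), monomeric CH2O (ca. 5 equiv, THF solution from cracked paraformaldehyde), THF, −40 → 0 °C; then AcOH
Reagents that add atoms: formaldehyde, C=O
Why: Proposed new method: fluoride removes the aryl silyl group, and phenoxide 12 pushes electron density through the syringyl ring into the strained C2–C5 cyclopropane bond, which opens to p-quinone methide/enolate 13; the enolate, stabilised by the lactone and benzyl ester carbonyls, adds to CH2=O (aldol, C4–C5 bond, 14) and the new alkoxide closes onto the quinone methide carbon (O3–C2 bond), a formal (3+2) annulation of a donor–acceptor cyclopropane with an aldehyde. The closest known reaction types are the Lewis-acid-catalysed (3+2) annulation of 2-arylcyclopropane-1,1-diesters with aldehydes to tetrahydrofurans and the fluoride-triggered opening of 2-(4-silyloxyaryl)cyclopropane-1,1-diesters to p-quinone methides that take up external nucleophiles by 1,6-addition; combining them into an aldehyde annulation under basic conditions on a lactone-fused, alkoxy-substituted cyclopropane is the new element. Ring B is the only ring closed, by a 5-exo-trig oxa-1,6-addition, while the lactone (ring A) is kept. C5 becomes quaternary with the CH2O arm cis to C2 because only that epimer can close to the cis-fused bicycle and the aldol is reversible; C2 is set in the ring closure with the aryl group on the convex (exo) face, cis to the benzyloxy group; C1 is not touched. The step needs cleavage of C2–C5 and not of the C1–C5 bond that the benzyloxy donor would break under Lewis acid activation, which the base-only, phenoxide-driven mode should secure; it also needs the aldol to outrun β-elimination of benzyloxide and intermolecular capture of the quinone methide, for which the malonate-type stabilisation of the enolate, the reactivity of monomeric formaldehyde and the intramolecular 5-exo closure are relied on.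

Step 8
Reactants: 15 benzyl (1S,5S,6R)-5-(benzyloxy)-6-(4-hydroxy-3,5-dimethoxyphenyl)-2-oxo-3,7-dioxabicyclo[3.3.0]octane-1-carboxylate
Product: 17 (1S,5S,6R)-5-hydroxy-6-(4-hydroxy-3,5-dimethoxyphenyl)-3,7-dioxabicyclo[3.3.0]octan-2-one, via malonic half-acid 16 (not isolated)
Conditions: H2 (1 atm), Pd(OH)2/C, EtOAc–EtOH, rt; filter; then toluene–pyridine, 100 °C
Reagents that add atoms: none
Why: Hydrogenolysis cleaves the benzyl ester and the tertiary benzyl ether, and the resulting α-carboxy lactone loses CO2 on warming (malonic half-acid decarboxylation); ketonisation of the lactone enol can only give the cis-fused bicycle, which sets C5–H.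

Step 9
Reactants: 17 (1S,5S,6R)-5-hydroxy-6-(4-hydroxy-3,5-dimethoxyphenyl)-3,7-dioxabicyclo[3.3.0]octan-2-one
Product: 18 (1S,5S,6R)-6-(4-hydroxy-3,5-dimethoxyphenyl)-3,7-dioxabicyclo[3.3.0]octane-2,5-diol (lactol, both C2 epimers)
Conditions: i-Bu2AlH (3.5 equiv), THF, −78 °C
Reagents that add atoms: none
Why: Partial reduction of a γ-lactone to the lactol with i-Bu2AlH at −78 °C (two equivalents are consumed by the phenol and the tertiary alcohol); the lactol stays closed, so the adjacent C5 centre should not epimerise.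

Step 10
Reactants: 19 4-bromo-2-methoxyphenol
Product: 20 (4-bromo-2-methoxyphenoxy)(tert-butyl)dimethylsilane
Conditions: TBSCl, imidazole, DMF, rt
Reagents that add atoms: tert-butyldimethylsilyl chloride (TBSCl), CC(C)(C)[Si](C)(C)Cl
Why: Standard phenol silylation masks the acidic OH so that the aryl Grignard reagent can be formed.

Step 11
Reactants: 18 (1S,5S,6R)-6-(4-hydroxy-3,5-dimethoxyphenyl)-3,7-dioxabicyclo[3.3.0]octane-2,5-diol; 20 (4-bromo-2-methoxyphenoxy)(tert-butyl)dimethylsilane
Product: 22 (2R,3S,4R)-4-[{4-[(tert-butyldimethylsilyl)oxy]-3-methoxyphenyl}(hydroxy)methyl]-2-(4-hydroxy-3,5-dimethoxyphenyl)-3-(hydroxymethyl)oxolan-3-ol (both carbinol epimers), via aryl Grignard reagent 21 (not isolated)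
Conditions: 20, Mg, THF, 40 °C; then 18 added to 21 (5 equiv), THF, 0 °C → rt
Reagents that add atoms: none
Why: Grignard addition to the open hydroxy-aldehyde form of the lactol, after three equivalents of reagent have deprotonated the OH groups, gives the benzylic carbinol at C6; its configuration does not matter because it is erased in step 12.

Step 12
Reactants: 22 (2R,3S,4R)-4-[{4-[(tert-butyldimethylsilyl)oxy]-3-methoxyphenyl}(hydroxy)methyl]-2-(4-hydroxy-3,5-dimethoxyphenyl)-3-(hydroxymethyl)oxolan-3-ol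
Product: 25 fraxiresinol, (1S,2R,5R,6S)-6-(4-hydroxy-3-methoxyphenyl)-2-(4-hydroxy-3,5-dimethoxyphenyl)-3,7-dioxabicyclo[3.3.0]octan-1-ol, via pentaol 23 (not isolated), via quinone methide 24 (not isolated)
Conditions: Bu4NF, THF, 0 °C; then 1 M aq. HCl to pH ca. 2, rt
Reagents that add atoms: none
Why: Desilylation and mild acid convert the p-hydroxybenzyl alcohol into its p-quinone methide, which the primary C8 hydroxyl traps in a 5-exo-trig oxa-1,6-addition (the biomimetic ring closure of furofuran lignans); the guaiacyl group should take the exo position trans to the C4–C5 bond, which sets C6, and closure by the tertiary OH would give a strained oxetane.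

**Compound list**

1 | syringaldehyde (4-hydroxy-3,5-dimethoxybenzaldehyde) | COc1cc(C=O)cc(OC)c1O | starting material
2 | 4-[(tert-butyldimethylsilyl)oxy]-3,5-dimethoxybenzaldehyde | COc1cc(C=O)cc(OC)c1O[Si](C)(C)C(C)(C)C | intermediate
3 | methyl 2-(benzyloxy)acetate | COC(=O)COCc1ccccc1 | starting material
4 | lithium 2-(benzyloxy)-1-{4-[(tert-butyldimethylsilyl)oxy]-3,5-dimethoxyphenyl}-3-methoxy-3-oxopropan-1-olate (racemic, both diastereomers) | COC(=O)C(OCc1ccccc1)C([O-])c1cc(OC)c(O[Si](C)(C)C(C)(C)C)c(OC)c1.[Li+] | intermediate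
5 | methyl 2-(benzyloxy)-3-{4-[(tert-butyldimethylsilyl)oxy]-3,5-dimethoxyphenyl}-3-[(methylsulfonyl)oxy]propanoate (racemic, both diastereomers) | COC(=O)C(OCc1ccccc1)C(OS(C)(=O)=O)c1cc(OC)c(O[Si](C)(C)C(C)(C)C)c(OC)c1 | intermediate
6 | methyl (Z)-2-(benzyloxy)-3-{4-[(tert-butyldimethylsilyl)oxy]-3,5-dimethoxyphenyl}prop-2-enoate | COC(=O)/C(OCc1ccccc1)=C/c1cc(OC)c(O[Si](C)(C)C(C)(C)C)c(OC)c1 | intermediate
7 | (Z)-2-(benzyloxy)-3-{4-[(tert-butyldimethylsilyl)oxy]-3,5-dimethoxyphenyl}prop-2-en-1-ol | OC/C(OCc1ccccc1)=C/c1cc(OC)c(O[Si](C)(C)C(C)(C)C)c(OC)c1 | intermediate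
8 | 3-(benzyloxy)-3-oxopropanoic acid (monobenzyl malonate) | OC(=O)CC(=O)OCc1ccccc1 | starting material
9 | benzyl (Z)-2-(benzyloxy)-3-{4-[(tert-butyldimethylsilyl)oxy]-3,5-dimethoxyphenyl}prop-2-en-1-yl propanedioate | O=C(CC(=O)OCc1ccccc1)OC/C(OCc1ccccc1)=C/c1cc(OC)c(O[Si](C)(C)C(C)(C)C)c(OC)c1 | intermediate
10 | 1-benzyl 3-[(Z)-2-(benzyloxy)-3-{4-[(tert-butyldimethylsilyl)oxy]-3,5-dimethoxyphenyl}prop-2-en-1-yl] 2-diazopropanedioate | O=C(OCc1ccccc1)C(=[N+]=[N-])C(=O)OC/C(OCc1ccccc1)=C/c1cc(OC)c(O[Si](C)(C)C(C)(C)C)c(OC)c1 | intermediate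
11 | benzyl (1S,5S,6S)-5-(benzyloxy)-6-{4-[(tert-butyldimethylsilyl)oxy]-3,5-dimethoxyphenyl}-2-oxo-3-oxabicyclo[3.1.0]hexane-1-carboxylate | O=C1OC[C@]2(OCc3ccccc3)[C@@H](c3cc(OC)c(O[Si](C)(C)C(C)(C)C)c(OC)c3)[C@]12C(=O)OCc1ccccc1 | intermediate
12 | tetrabutylammonium 4-[(1S,5S,6S)-1-(benzyloxycarbonyl)-5-(benzyloxy)-2-oxo-3-oxabicyclo[3.1.0]hexan-6-yl]-2,6-dimethoxyphenolate | O=C1OC[C@]2(OCc3ccccc3)[C@@H](c3cc(OC)c([O-])c(OC)c3)[C@]12C(=O)OCc1ccccc1.CCCC[N+](CCCC)(CCCC)CCCC | intermediate
13 | tetrabutylammonium enolate of benzyl (4S)-4-(benzyloxy)-4-[(3,5-dimethoxy-4-oxocyclohexa-2,5-dien-1-ylidene)methyl]-2-oxooxolane-3-carboxylate | [O-]C(OCc1ccccc1)=C1C(=O)OC[C@]1(OCc1ccccc1)C=C1C=C(OC)C(=O)C(OC)=C1.CCCC[N+](CCCC)(CCCC)CCCC | intermediate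
14 | tetrabutylammonium {(3S,4S)-4-(benzyloxy)-3-(benzyloxycarbonyl)-4-[(3,5-dimethoxy-4-oxocyclohexa-2,5-dien-1-ylidene)methyl]-2-oxooxolan-3-yl}methanolate | [O-]C[C@]1(C(=O)OCc2ccccc2)C(=O)OC[C@]1(OCc2ccccc2)C=C2C=C(OC)C(=O)C(OC)=C2.CCCC[N+](CCCC)(CCCC)CCCC | intermediate
15 | benzyl (1S,5S,6R)-5-(benzyloxy)-6-(4-hydroxy-3,5-dimethoxyphenyl)-2-oxo-3,7-dioxabicyclo[3.3.0]octane-1-carboxylate | O=C1OC[C@]2(OCc3ccccc3)[C@@H](c3cc(OC)c(O)c(OC)c3)OC[C@]12C(=O)OCc1ccccc1 | intermediate
16 | (1S,5S,6R)-5-hydroxy-6-(4-hydroxy-3,5-dimethoxyphenyl)-2-oxo-3,7-dioxabicyclo[3.3.0]octane-1-carboxylic acid | O=C1OC[C@]2(O)[C@@H](c3cc(OC)c(O)c(OC)c3)OC[C@]12C(=O)O | intermediate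
17 | (1S,5S,6R)-5-hydroxy-6-(4-hydroxy-3,5-dimethoxyphenyl)-3,7-dioxabicyclo[3.3.0]octan-2-one | O=C1OC[C@]2(O)[C@@H](c3cc(OC)c(O)c(OC)c3)OC[C@H]12 | intermediate
18 | (1S,5S,6R)-6-(4-hydroxy-3,5-dimethoxyphenyl)-3,7-dioxabicyclo[3.3.0]octane-2,5-diol (lactol, both C2 epimers) | OC1OC[C@]2(O)[C@@H](c3cc(OC)c(O)c(OC)c3)OC[C@H]12 | intermediate
19 | 4-bromo-2-methoxyphenol | COc1cc(Br)ccc1O | starting material
20 | (4-bromo-2-methoxyphenoxy)(tert-butyl)dimethylsilane | COc1cc(Br)ccc1O[Si](C)(C)C(C)(C)C | intermediate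
21 | {4-[(tert-butyldimethylsilyl)oxy]-3-methoxyphenyl}magnesium bromide | COc1cc([Mg]Br)ccc1O[Si](C)(C)C(C)(C)C | intermediate
22 | (2R,3S,4R)-4-[{4-[(tert-butyldimethylsilyl)oxy]-3-methoxyphenyl}(hydroxy)methyl]-2-(4-hydroxy-3,5-dimethoxyphenyl)-3-(hydroxymethyl)oxolan-3-ol (both carbinol epimers) | OC[C@]1(O)[C@@H](c2cc(OC)c(O)c(OC)c2)OC[C@@H]1C(O)c1ccc(O[Si](C)(C)C(C)(C)C)c(OC)c1 | intermediate
23 | (2R,3S,4R)-4-[hydroxy(4-hydroxy-3-methoxyphenyl)methyl]-2-(4-hydroxy-3,5-dimethoxyphenyl)-3-(hydroxymethyl)oxolan-3-ol (both carbinol epimers) | OC[C@]1(O)[C@@H](c2cc(OC)c(O)c(OC)c2)OC[C@@H]1C(O)c1ccc(O)c(OC)c1 | intermediate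
24 | p-quinone methide of 23: 2-methoxy-4-methylidenecyclohexa-2,5-dien-1-one whose methylidene carbon carries the oxolane of 23 (ring configurations as in 23) | OC[C@]1(O)[C@@H](c2cc(OC)c(O)c(OC)c2)OC[C@@H]1C=C1C=CC(=O)C(OC)=C1 | intermediate
25 | fraxiresinol, (1S,2R,5R,6S)-6-(4-hydroxy-3-methoxyphenyl)-2-(4-hydroxy-3,5-dimethoxyphenyl)-3,7-dioxabicyclo[3.3.0]octan-1-ol | COc1cc([C@H]2OC[C@]3(O)[C@@H](c4cc(OC)c(O)c(OC)c4)OC[C@H]23)ccc1O | target

**Step count and risks**

Total step count: 12. Longest linear sequence: 11 steps (steps 1–9, 11 and 12 from syringaldehyde; step 10 prepares the aryl bromide for the Grignard reagent).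

Steps most likely to fail:

Step 7 (Proposed new method). The phenoxide-driven ring opening may be too slow at low temperature. The quinone methide may be consumed by intermolecular addition or oligomerisation before the aldol takes place. The enolate may expel benzyloxide. The fallback is stepwise, uses known reaction types, sets out from 11 and returns at 15. Compound 11 is opened reductively with Bu4NF in THF containing NaBH4 (fluoride-triggered quinone methide formation, then 1,6-hydride addition) to give benzyl (4S)-4-(benzyloxy)-4-(4-hydroxy-3,5-dimethoxybenzyl)-2-oxooxolane-3-carboxylate F1. Hydroxymethylation of its malonate-type C–H with aqueous CH2O and KHCO3 should give benzyl (3S,4S)-4-(benzyloxy)-4-(4-hydroxy-3,5-dimethoxybenzyl)-3-(hydroxymethyl)-2-oxooxolane-3-carboxylate F2; its C3 epimer is recycled through base-mediated retro-aldol and aldol. Oxidation of the 4-alkyl-2,6-dimethoxyphenol with Ag2O in CH2Cl2 regenerates the p-quinone methide, which the hydroxymethyl group traps at once in a 5-exo closure to give 15.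

Step 6. Enantiofacial discrimination on the trisubstituted enol ether may be insufficient. The carbene may attack the benzyl ether oxygen (oxonium ylide formation). Reversible heterolysis of the push–pull cyclopropane may erode configuration at the benzyloxy carbon. The fallback replaces asymmetric catalysis by resolution, sets out from 10 and returns at 11. Cyclopropanation of 10 with achiral Rh2(esp)2 in CH2Cl2 gives racemic material, i.e. 11 together with its mirror image benzyl (1R,5R,6R)-5-(benzyloxy)-6-{4-[(tert-butyldimethylsilyl)oxy]-3,5-dimethoxyphenyl}-2-oxo-3-oxabicyclo[3.1.0]hexane-1-carboxylate F3. The two are separated by preparative chromatography on a chiral stationary phase and 11 is carried on.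

Step 8. Hydrogenolytic opening of ring B at the benzylic C2–O3 bond may compete with the slow cleavage of the hindered tertiary benzyl ether, or decarboxylation may be incomplete. The fallback avoids hydrogen, sets out from 15 and returns at 17. Saponification with LiOH in THF/H2O cleaves the benzyl ester and opens the lactone, giving after acidification (4S,5R)-4-(benzyloxy)-4-(hydroxymethyl)-5-(4-hydroxy-3,5-dimethoxyphenyl)oxolane-3,3-dicarboxylic acid F4. On heating in toluene this relactonises and decarboxylates to (1S,5S,6R)-5-(benzyloxy)-6-(4-hydroxy-3,5-dimethoxyphenyl)-3,7-dioxabicyclo[3.3.0]octan-2-one F5. The tertiary benzyl ether is then removed with BCl3 and pentamethylbenzene as cation scavenger (CH2Cl2, −78 °C) to give 17.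

Further compounds
F1 | step 7 | benzyl (4S)-4-(benzyloxy)-4-(4-hydroxy-3,5-dimethoxybenzyl)-2-oxooxolane-3-carboxylate (both C3 epimers) | O=C1OC[C@@](Cc2cc(OC)c(O)c(OC)c2)(OCc2ccccc2)C1C(=O)OCc1ccccc1
F2 | step 7 | benzyl (3S,4S)-4-(benzyloxy)-4-(4-hydroxy-3,5-dimethoxybenzyl)-3-(hydroxymethyl)-2-oxooxolane-3-carboxylate | O=C1OC[C@@](Cc2cc(OC)c(O)c(OC)c2)(OCc2ccccc2)[C@@]1(CO)C(=O)OCc1ccccc1
F3 | step 6 | benzyl (1R,5R,6R)-5-(benzyloxy)-6-{4-[(tert-butyldimethylsilyl)oxy]-3,5-dimethoxyphenyl}-2-oxo-3-oxabicyclo[3.1.0]hexane-1-carboxylate (mirror image of 11) | O=C1OC[C@@]2(OCc3ccccc3)[C@H](c3cc(OC)c(O[Si](C)(C)C(C)(C)C)c(OC)c3)[C@@]12C(=O)OCc1ccccc1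
F4 | step 8 | (4S,5R)-4-(benzyloxy)-4-(hydroxymethyl)-5-(4-hydroxy-3,5-dimethoxyphenyl)oxolane-3,3-dicarboxylic acid | OC[C@]1(OCc2ccccc2)[C@@H](c2cc(OC)c(O)c(OC)c2)OCC1(C(=O)O)C(=O)O
F5 | step 8 | (1S,5S,6R)-5-(benzyloxy)-6-(4-hydroxy-3,5-dimethoxyphenyl)-3,7-dioxabicyclo[3.3.0]octan-2-one | O=C1OC[C@]2(OCc3ccccc3)[C@@H](c3cc(OC)c(O)c(OC)c3)OC[C@H]12
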